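The route rests on cutting N1–C2 of the pyrrole ring. The feature exploited is the C2–Br bond beside N1. It is read as the halogen that remains when an anilide nitrogen displaces the twin bromine of a 1,1-dibromoalkene. One metal-free operation with base thus forms N1–C2, closes the pyrrole ring onto the benzene ring and leaves bromine on C2. The C5 and C6 bromides stay intact and C3 stays free. The substrate is an N-mesyl 2-(2,2-dibromovinyl)aniline brominated at C4 and C5, made by Ramirez olefination, nitro reduction, bromination and mesylation. Mesyl-to-methyl exchange in one flask and a Vilsmeier formylation finish the target.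

Key step: step 5

Remark on the chemistry: C1, C2, C4 and C5 of the anilines become C7a, C3a, C5 and C6 of the indole. Bromine introduced para to nitrogen therefore ends at indole C5, and the bromine of the starting aldehyde ends at C6. The target has no stereocentre and the dibromoalkene has no E/Z isomers.
Assumption: the key step is drawn through the bromoalkyne. Direct addition–elimination at the CBr2 carbon would give the same product and change nothing else.

Step 1
Reactants: 1 4-bromo-2-nitrobenzaldehyde; 2 carbon tetrabromide
Product: 3 4-bromo-1-(2,2-dibromovinyl)-2-nitrobenzene
Conditions: CBr4 (1.5 equiv), PPh3 (3 equiv), CH2Cl2, 0 °C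
Reagents that add atoms: carbon tetrabromide, BrC(Br)(Br)Br
Why: Ramirez gem-dibromoolefination, in which PPh3 and CBr4 form Ph3P=CBr2 and this ylide undergoes a Wittig reaction with the electron-poor aldehyde, while the nitro group and the aryl bromide are inert at 0 °C.

Step 2
Reactants: 3 4-bromo-1-(2,2-dibromovinyl)-2-nitrobenzene
Product: 4 5-bromo-2-(2,2-dibromovinyl)aniline
Conditions: SnCl2·2H2O (5 equiv), EtOH, reflux; aq. NaHCO3 work-up
Reagents that add atoms: none
Why: Chemoselective nitro reduction by divalent tin, the standard method for 2-nitro-β,β-dibromostyrenes, transfers electrons and protons only to the nitro group and, unlike catalytic hydrogenation, leaves aryl and vinylic C–Br bonds alone.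

Step 3
Reactants: 4 5-bromo-2-(2,2-dibromovinyl)aniline
Product: 5 4,5-dibromo-2-(2,2-dibromovinyl)aniline
Conditions: NBS (1.0 equiv), DMF, 0 °C, dark
Reagents that add atoms: N-bromosuccinimide, O=C1CCC(=O)N1Br
Why: Electrophilic aromatic bromination governed by the amino group goes to the open para position C4, because the only free ortho position C6 is squeezed between NH2 and Br and the electron-poor dibromoalkene does not react with NBS.

Step 4
Reactants: 5 4,5-dibromo-2-(2,2-dibromovinyl)aniline; 6 methanesulfonyl chloride
Product: 7 N-[4,5-dibromo-2-(2,2-dibromovinyl)phenyl]methanesulfonamide
Conditions: MsCl (1.1 equiv), pyridine, CH2Cl2, 0 °C → rt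
Reagents that add atoms: methanesulfonyl chloride, CS(=O)(=O)Cl
Why: N-sulfonylation of a primary aniline, in which pyridine takes up HCl but is too weak to deprotonate the product sulfonamide, so that together with the ortho substituent a second mesylation is held back.

Step 5
Reactants: 7 N-[4,5-dibromo-2-(2,2-dibromovinyl)phenyl]methanesulfonamide
Product: 9 2,5,6-tribromo-1-(methylsulfonyl)indole, via bromoalkyne sulfonamide 8 (not isolated)
Conditions: Cs2CO3 (2.5 equiv), dry DMF, 100 °C, N2
Reagents that add atoms: none
Why: Cs2CO3 first deprotonates the acidic N–H and then removes the vinylic hydrogen together with the bromine trans to it, giving bromoalkyne 8, whose sulfonamide anion adds to the bromine-bearing alkyne carbon before hydrogencarbonate protonates the resulting C3 vinyl anion (attack of nitrogen on the CBr2 carbon followed by loss of bromide would end at the same product). The closest known reaction type is the transition-metal-free, carbonate-promoted cyclisation of N-sulfonyl 2-(2,2-dibromovinyl)anilines to 2-bromoindoles, a relative of the 5-endo closure of difluorovinyl sulfonanilides to 2-fluoroindoles and of copper- or palladium-catalysed aminations of gem-dihaloalkenes. The pyrrole ring closes in the 5-endo-dig mode (5-endo-trig on the addition–elimination path) and this forms the N1–C2 bond. No stereocentre is created. The step needs chemoselectivity for one vinylic bromine over the two aryl bromines: without a metal nothing can insert into C4–Br or C5–Br of 7, these unactivated positions do not undergo nucleophilic aromatic substitution by a sulfonamide anion, and only the alkene terminus lies within reach of a five-membered closure. The second vinylic bromine is kept because aromatisation ends the sequence and the C2–Br bond of an N-sulfonylindole has no elimination or addition–elimination outlet under carbonate.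

Step 6
Reactants: 9 2,5,6-tribromo-1-(methylsulfonyl)indole
Product: 11 2,5,6-tribromo-1-methylindole, via 2,5,6-tribromoindole 10 (not isolated)
Conditions: KOH (powdered, 5 equiv), DMSO, rt → 40 °C; then MeI (3 equiv), rt, same flask
Reagents that add atoms: iodomethane, CI
Why: Hydroxide cleaves the N–S bond of the electron-poor N-sulfonylindole (sulfonamide hydrolysis, helped by the good tribromoindolide leaving group) and the potassium indolide so formed undergoes SN2 N-methylation under standard KOH/DMSO indole alkylation conditions, which spares the isolation of the labile N–H 2-bromoindole 10.

Step 7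
Reactants: 11 2,5,6-tribromo-1-methylindole
Product: 13 2,5,6-tribromo-1-methylindole-3-carbaldehyde, via C3 iminium bromide 12 (not isolated)
Conditions: POBr3 (2 equiv), DMF, 0 → 60 °C; then aq. NaOAc, rt
Reagents that add atoms: N,N-dimethylformamide, CN(C)C=O; water, O
Why: Vilsmeier–Haack formylation, in which the bromoiminium salt from DMF and POBr3 attacks C3, the only open and most nucleophilic pyrrole position, and buffered hydrolysis of iminium 12 gives the aldehyde without hydroxide attack at C2, while bromide as the only halide present makes any exchange at the activated C2 position degenerate.

Compound list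
1 | 4-bromo-2-nitrobenzaldehyde | O=Cc1ccc(Br)cc1[N+](=O)[O-] | starting material
2 | carbon tetrabromide | BrC(Br)(Br)Br | starting material
3 | 4-bromo-1-(2,2-dibromovinyl)-2-nitrobenzene | O=[N+]([O-])c1cc(Br)ccc1C=C(Br)Br | intermediate
4 | 5-bromo-2-(2,2-dibromovinyl)aniline | Nc1cc(Br)ccc1C=C(Br)Br | intermediate
5 | 4,5-dibromo-2-(2,2-dibromovinyl)aniline | Nc1cc(Br)c(Br)cc1C=C(Br)Br | intermediate
6 | methanesulfonyl chloride | CS(=O)(=O)Cl | starting material
7 | N-[4,5-dibromo-2-(2,2-dibromovinyl)phenyl]methanesulfonamide | CS(=O)(=O)Nc1cc(Br)c(Br)cc1C=C(Br)Br | intermediate
8 | N-[4,5-dibromo-2-(bromoethynyl)phenyl]methanesulfonamide (formed in the flask) | CS(=O)(=O)Nc1cc(Br)c(Br)cc1C#CBr | intermediate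
9 | 2,5,6-tribromo-1-(methylsulfonyl)indole | CS(=O)(=O)n1c(Br)cc2cc(Br)c(Br)cc21 | intermediate
10 | 2,5,6-tribromo-1H-indole (present in the flask as its potassium salt) | Brc1cc2cc(Br)c(Br)cc2[nH]1 | intermediate
11 | 2,5,6-tribromo-1-methylindole | Cn1c(Br)cc2cc(Br)c(Br)cc21 | intermediate
12 | dimethyl[(2,5,6-tribromo-1-methylindol-3-yl)methylidene]ammonium bromide (formed in the flask) | C[N+](C)=Cc1c(Br)n(C)c2cc(Br)c(Br)cc12.[Br-] | intermediate
13 | 2,5,6-tribromo-1-methylindole-3-carbaldehyde | Cn1c(Br)c(C=O)c2cc(Br)c(Br)cc21 | target

Total step count: 7
Longest linear sequence: 7

Steps most likely to fail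

1. Step 5 (key step).
- What may go wrong: the sequence may stall after dehydrobromination. The haloalkyne may be diverted by dimethylamine released from hot DMF or by traces of water. The mesyl group may be lost before ring closure.
- Fallback: the N1–C2 bond is made by cross-coupling instead of elimination–addition, and without any sulfonamide. Setting out from aniline 5, catalytic Pd(PtBu3)2 with K2CO3 in dilute toluene at 100 °C should effect an intramolecular Buchwald–Hartwig-type vinylic amination. Zerovalent palladium carrying this very bulky phosphine inserts reversibly into C–Br bonds. Only the insertion that is followed by fast ring-closing amination is therefore productive, and the aryl bromides and the new C2–Br bond are handed back.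
- Return: the product is 2,5,6-tribromoindole 10, which is passed crude into the KOH/DMSO/MeI stage of step 6. The detour returns to the route at 10, skips steps 4 and 5 and makes no compound outside the list (F0).

2. Step 7.
- What may go wrong: electrophilic attack on a ring carrying three bromines may be sluggish. That would force temperatures at which displacement of the C2 halogen at the iminium stage begins.
- Fallback: the polarity at C3 is inverted. Setting out from 11, NIS in DMF at rt should iodinate the free C3 position, a much easier substitution than formylation, to give 2,5,6-tribromo-3-iodo-1-methylindole F1. Treatment with iPrMgCl·LiCl in THF at −40 °C should exchange only the iodine, since iodine–magnesium exchange far outruns bromine–magnesium exchange at this temperature. This gives (2,5,6-tribromo-1-methylindol-3-yl)magnesium chloride F2.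
- Return: quenching with DMF and then water returns to the route at 13.

3. Step 3.
- What may go wrong: the free aniline may be brominated twice, attacked at the ortho position or oxidised by the reagent.
- Fallback: the order of steps 3 and 4 is reversed so that the ring is tamed before halogenation. Setting out from 4, MsCl and pyridine in CH2Cl2 give N-[5-bromo-2-(2,2-dibromovinyl)phenyl]methanesulfonamide F3. Its less activated ring should then take up a single bromine para to nitrogen with NBS in MeCN at rt to 50 °C.
- Return: the detour rejoins the route at 7.

Further compounds
F0 | step 5 | none | none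
F1 | step 7 | 2,5,6-tribromo-3-iodo-1-methylindole | Cn1c(Br)c(I)c2cc(Br)c(Br)cc21
F2 | step 7 | (2,5,6-tribromo-1-methylindol-3-yl)magnesium chloride | Cn1c(Br)c([Mg]Cl)c2cc(Br)c(Br)cc21
F3 | step 3 | N-[5-bromo-2-(2,2-dibromovinyl)phenyl]methanesulfonamide | CS(=O)(=O)Nc1cc(Br)ccc1C=C(Br)Br
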